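**Remark on the chemistry (assumption):** (S)-carvone 1, acrylonitrile 3 and umbelliferone 14 are bought. Drimane numbering is used for all compounds: C1–C10 are the decalin carbons, C11 is the CH2O carbon on C9, C12 is the methyl on C8. "Open face" means the face of ring B opposite to the C10 methyl group.

## Analysis of the target

The target is the umbelliferone ether of a trans-fused drimane decalin. Ring A carries the C3 ketone next to the gem-dimethyl quaternary C4; ring B carries the C6 acetate, the C7=C8 alkene with its C8 methyl, the C9–CH2OAr arm and the angular methyl on quaternary C10. The four stereocentres C6–C5–C10–C9 are contiguous on ring B, (5S,6R,9R,10S): H5 is trans to the C10 methyl, C11 is cis to it, and the acetoxy group is trans to it (equatorial, H5/H6 trans-diaxial). This decalin is the mirror image of the one in the common drimane and labdane chiral pool, so semisynthesis from that pool is excluded. Sensitive groups are the allylic acetate (ionisable, labile to zerovalent palladium), the coumarin (lactone, Michael and radical acceptor) and the C3 ketone, which must be told apart from any ring-B carbonyl. The hard points are the congested C4–C5–C10 array with two quaternary carbons and the equatorial C6 oxygen. Hydride reduction of a C6 ketone would come from the open face, away from the syn-axial C10 and C4 methyls, and give the axial epimer, so the oxygen must be delivered to an sp2 C6–H carbon from the open face. The structural feature that invites the strategy is that ring B is a disguised carvone: C9 at the carbonyl level, C8 methyl on the alkene, and C5 bearing C4 with its two methyls, which is an isopropenyl group. The C3 ketone next to quaternary C4 is then the trace of a tertiary C4 radical adding to a C3 nitrile.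

## Retrosynthetic reasoning

**16 ⇒ 15 ⇒ 13 + 14.** The acetate and the aryl ether go on last. Acetylation of 15 retains configuration, so C6 must arrive correct. The C11–O bond is cut to diol 13 and umbelliferone 14 (Mitsunobu at the primary alcohol). The coumarin is attached late because it would not survive the ylide, hydride and radical steps.

**13 ⇒ 12 ⇒ 11 ⇒ 10.** The C9–H bond is cut back to the C9–O bond of vinyl oxirane 11 (palladium/formate hydrogenolysis with inversion, via 12). The C9–C11 bond is cut back to the C9 ketone of 10 (sulfonium methylide). Both forward steps use the open face of ring B, so H9 ends anti and C11 cis to the C10 methyl. The C9 carbonyl is the original carvone carbonyl.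

**10 ⇒ 9 ⇒ 8 ⇒ 7.** The C6–O bond is cut here and not at a C6 ketone. In the forward sense the conjugated enone 7 is deconjugated to the β,γ-enone 8, a peracid epoxidises the isolated C6=C7 alkene from the open face (9), and base opens the β,γ-epoxy ketone to the γ-hydroxy enone 10. The oxygen is thus delivered to C6 and not a hydrogen, which gives the equatorial epimer that reduction cannot give.

**7 ⇒ 6.** The C3 ketone is masked as its dimethyl ketal so that only the hindered C9 carbonyl meets the ylide; the ketal falls off in the acidic work-up of step 8.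

**6 ⇒ 5 ⇒ 4 (key).** Ring A is opened at the C3–C4 bond. C3 becomes a nitrile carbon and C4 the internal carbon of an isopropenyl group. Precursor 4 is a monocyclic carvone derivative with two stereocentres. The forward reaction must make a bond between a carbonyl carbon and a quaternary carbon, create the gem-dimethyl group, and close a trans-decalin.

**4 ⇒ 2 + 3 ⇒ 1.** The two C10 substituents come from two α′-alkylations of (S)-carvone 1. Methyl goes in first (2) and the cyanoethyl group second (Michael addition to 3), because the second electrophile enters anti to the isopropenyl group and must end trans to it.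

## Alternatives that were turned down

**Alternative 1: biomimetic epoxy-polyene cyclisation (textbook).** The C4–C5 and C9–C10 bonds are cut together. Forward, the (R)-10′,11′-epoxide of the farnesyl umbelliferyl ether, A1, is cyclised by a Lewis acid to the 3-hydroxydrim-7-en-11-yl ether A2, with C5, C9 and C10 relayed from the epoxide. It was turned down because C6 is a saturated tether carbon that takes no part in the cyclisation. It must be oxidised afterwards, next to the alkene and in the presence of the coumarin and the C3 carbonyl, which leads to the 7-en-6-one A3. Hydride attacks A3 from the open face and gives the axial C6 epimer. The cyclisation also gives alkene isomers and monocyclic products, and the non-natural epoxide needs its own enantioselective step.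

**Alternative 2: Wieland–Miescher ketone.** Ring A is cut at C4–C5 and C1–C10 (Robinson annulation). Forward, the D-proline-catalysed annulation gives (R)-Wieland–Miescher ketone A4, and deconjugative gem-dimethylation gives the Δ5-3,9-dione A5. Hydroboration of that alkene would set C5 and C6 correctly. It was turned down on step economy: the annulation builds only the bare decalin. The C8 methyl, the C7=C8 alkene, C11 and the C6 oxygen are each added later, with repeated protection and redox changes at C3 and C9, for well over a dozen steps.

**Alternative 3: Diels–Alder annulation of ring A onto a quinone monoketal.** Ring A is cut at C4–C5 and C1–C10. Forward, 4,4-dimethoxy-2,6-dimethylcyclohexa-2,5-dienone A6 and 4-methyl-3-(triisopropylsilyloxy)penta-1,3-diene A7 would combine under a chiral oxazaborolidinium Lewis acid to adduct A8, which holds every skeletal carbon except C11. It was turned down for three reasons.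
- The cycloaddition can only give the cis ring fusion. Correction needs epimerisation at C5 through the C6 ketone, and in a 4,4-dimethyl-6-oxo decalin with a flat enedione ring B the cis isomer is expected to be at least as stable as the trans.
- The C6 carbonyl must then be reduced, which again gives the axial epimer.
- A diene with a cis methyl on its reacting terminus is a poor partner for an α-methyl, β-neopentyl dienophile.

Key step: step 3

## Route

**Step 1**
Reactants: 1 (S)-(+)-carvone, (5S)-2-methyl-5-(prop-1-en-2-yl)cyclohex-2-en-1-one
Product: 2 (5S,6R)-2,6-dimethyl-5-(prop-1-en-2-yl)cyclohex-2-en-1-one (6-methylcarvone; trans epimer shown, the cis epimer is carried along)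
Conditions: LiN(i-Pr)2, THF, −78 °C; MeI, −78 → 0 °C
Reagents that add atoms: iodomethane, CI
Why: Kinetic α′-deprotonation gives the cross-conjugated enolate, which is methylated by SN2 alkylation; the new centre is planarised again in step 2, so its configuration does not matter.

**Step 2**
Reactants: 2 (5S,6R)-2,6-dimethyl-5-(prop-1-en-2-yl)cyclohex-2-en-1-one; 3 acrylonitrile
Product: 4 3-[(1R,6R)-1,3-dimethyl-2-oxo-6-(prop-1-en-2-yl)cyclohex-3-en-1-yl]propanenitrile (cyanoethyl trans, methyl cis to the isopropenyl group)
Conditions: LiN(i-Pr)2 (0.98 equiv), THF, −78 → −40 °C; 3, −78 °C; AcOH quench at −78 °C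
Reagents that add atoms: none
Why: Michael addition of the tetrasubstituted α′-enolate to 3 occurs on the enolate face anti to the neighbouring isopropenyl group, which sets quaternary C10 with the chain trans and the methyl cis to C4; the cold quench protonates the lithiated nitrile before it can add back to the enone.

**Step 3**
Reactants: 4 3-[(1R,6R)-1,3-dimethyl-2-oxo-6-(prop-1-en-2-yl)cyclohex-3-en-1-yl]propanenitrile
Product: 6 (5R,10R)-11-nordrim-7-ene-3,9-dione (trans-fused), via ketimine 5 (not isolated)
Conditions: Fe(acac)3 (30 mol%), PhSiH3 (2.5 equiv, slow addition), EtOH (0.02 M), 60 °C; then 1 M aq. HCl, THF, rt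
Reagents that add atoms: water, O
Why: An iron hydride formed from Fe(acac)3, PhSiH3 and ethanol transfers a hydrogen atom to the terminal CH2 of the electron-rich isopropenyl group, which turns that CH2 into the second C4 methyl and leaves a tertiary radical at C4. The radical adds 6-exo-dig to the nitrile carbon C3 and closes ring A through the C3–C4 bond; the iminyl radical is reduced by divalent iron and protonated to ketimine 5, trivalent iron is regenerated, and aqueous acid hydrolyses 5 to ketone 6. The closest known reaction type is the iron-hydride reductive cyclisation of alkenyl nitriles to α-quaternary cycloalkanones, and the related alkene–ketone couplings. No new stereocentre is formed, since C4 carries two methyls. The ring fusion follows from C5 and C10: their two ring-forming bonds are trans and both equatorial on ring B, so only the trans-decalin can close through a chair-like transition state. The step needs hydrogen-atom transfer to the isopropenyl group and not to the enone, which the electrophilic metal hydride secures by preferring the electron-rich, unhindered alkene. It also needs cyclisation faster than quenching of the radical, which is helped by the Thorpe–Ingold effect of quaternary C10, by high dilution and by slow addition of the silane. The enone cannot trap the radical within the molecule (only a four-membered ring could form), so the nitrile is the only acceptor in reach.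

**Step 4**
Reactants: 6 (5R,10R)-11-nordrim-7-ene-3,9-dione
Product: 7 (5R,10R)-3,3-dimethoxy-11-nordrim-7-en-9-one
Conditions: HC(OMe)3, MeOH, p-TsOH·H2O (cat.), rt; Et3N quench
Reagents that add atoms: trimethyl orthoformate, COC(OC)OC
Why: Acid-catalysed ketalisation with the orthoformate as water scavenger; only the saturated C3 ketone reacts, because the C9 carbonyl is conjugated and flanked by quaternary C10 and the C8 methyl.

**Step 5**
Reactants: 7 (5R,10R)-3,3-dimethoxy-11-nordrim-7-en-9-one
Product: 8 (5R,10R)-3,3-dimethoxy-11-nordrim-6-en-9-one (C8 epimers, used crude)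
Conditions: KOt-Bu (4 equiv), t-BuOH/THF, rt, argon; inverse quench into 10% aq. AcOH, 0 °C
Reagents that add atoms: none
Why: Classical enone deconjugation: γ-deprotonation at C6 gives the extended dienolate (C10 is quaternary, so there is no α′ proton), and kinetic protonation at the α-carbon C8 gives the β,γ-enone; C8 becomes sp2 again in step 6.

**Step 6**
Reactants: 8 (5R,10R)-3,3-dimethoxy-11-nordrim-6-en-9-one
Product: 10 (5R,6R,10R)-6-hydroxy-3,3-dimethoxy-11-nordrim-7-en-9-one, via epoxide 9 (not isolated)
Conditions: m-CPBA, NaHCO3, CH2Cl2, 0 °C; then Et3N, rt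
Reagents that add atoms: 3-chloroperoxybenzoic acid, OOC(=O)c1cccc(Cl)c1
Why: Prilezhaev epoxidation of the isolated C6=C7 alkene occurs on the open face, away from the syn-axial C10 and C4 methyls; E1cB opening of the β,γ-epoxy ketone (loss of H8, cleavage of C7–O) then gives the γ-hydroxy enone. The C6–O bond made in the epoxidation is kept, so the hydroxyl is equatorial and trans to the C10 methyl, as in the conversion of 5α,6α-epoxy-3-keto steroids into 6α-hydroxy-4-en-3-ones.

**Step 7**
Reactants: 10 (5R,6R,10R)-6-hydroxy-3,3-dimethoxy-11-nordrim-7-en-9-one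
Product: 11 (5S,6R,9R,10R)-9,11-epoxy-3,3-dimethoxydrim-7-en-6-ol (spiro-oxirane, CH2 on the open face)
Conditions: Me3S+ I− (3 equiv), n-BuLi (2.9 equiv), THF, −10 °C; then 10, −10 °C → rt
Reagents that add atoms: trimethylsulfonium iodide, C[S+](C)C.[I-]
Why: Corey–Chaykovsky epoxidation: the small sulfonium methylide adds 1,2 to the hindered enone carbonyl (as with 2,6,6-trimethylcyclohex-2-enone) along the axial direction anti to the C10 methyl, so CH2 sits on the open face and oxygen on the methyl face; the first equivalent only deprotonates the C6 hydroxyl, and the ketal hides C3.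

**Step 8**
Reactants: 11 (5S,6R,9R,10R)-9,11-epoxy-3,3-dimethoxydrim-7-en-6-ol
Product: 13 (5S,6R,9R,10S)-6,11-dihydroxydrim-7-en-3-one, via diol ketal 12 (not isolated)
Conditions: Pd2(dba)3·CHCl3 (2.5 mol%), PBu3 (10 mol%), HCO2H, Et3N, 1,4-dioxane, rt; then 1 M aq. HCl, THF, 0 °C → rt
Reagents that add atoms: water, O
Why: Palladium-catalysed formate hydrogenolysis of an alkenyl oxirane: zerovalent palladium ionises the tertiary allylic C9–O bond from the open face (anti to oxygen), and the palladium hydride formed from formate delivers hydrogen to the more substituted allyl terminus C9 on that same face. The net inversion places H9 anti and C11 cis to the C10 methyl and keeps the C7=C8 alkene; the acidic work-up hydrolyses the dimethyl ketal.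

**Step 9**
Reactants: 13 (5S,6R,9R,10S)-6,11-dihydroxydrim-7-en-3-one; 14 umbelliferone (7-hydroxy-2H-chromen-2-one)
Product: 15 (5S,6R,9R,10S)-6-hydroxy-11-[(2-oxo-2H-chromen-7-yl)oxy]drim-7-en-3-one
Conditions: PPh3, DIAD, THF, 0 °C → rt
Reagents that add atoms: none
Why: Mitsunobu etherification with an acidic phenol; the primary C11 alcohol is activated, while the secondary C6 alcohol, flanked by C5 with its two quaternary neighbours, is not. C11 is not a stereocentre.

**Step 10**
Reactants: 15 (5S,6R,9R,10S)-6-hydroxy-11-[(2-oxo-2H-chromen-7-yl)oxy]drim-7-en-3-one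
Product: 16 (5S,6R,9R,10S)-6-acetoxy-11-[(2-oxo-2H-chromen-7-yl)oxy]drim-7-en-3-one (target, CNP0140705.2)
Conditions: Ac2O, DMAP (cat.), pyridine, CH2Cl2, rt
Reagents that add atoms: acetic anhydride, CC(=O)OC(C)=O
Why: DMAP-catalysed acylation of the equatorial allylic alcohol with retention; the labile allylic acetate is made last.

## Compound list

1 | (S)-(+)-carvone, (5S)-2-methyl-5-(prop-1-en-2-yl)cyclohex-2-en-1-one | CC1=CC[C@@H](CC1=O)C(C)=C | starting material
2 | (5S,6R)-2,6-dimethyl-5-(prop-1-en-2-yl)cyclohex-2-en-1-one (trans epimer shown) | C1C=C(C)C(=O)[C@H](C)[C@H]1C(C)=C | intermediate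
3 | acrylonitrile | C=CC#N | starting material
4 | 3-[(1R,6R)-1,3-dimethyl-2-oxo-6-(prop-1-en-2-yl)cyclohex-3-en-1-yl]propanenitrile | C1C=C(C)C(=O)[C@](C)(CCC#N)[C@H]1C(C)=C | intermediate
5 | (5R,10R)-3-imino-11-nordrim-7-en-9-one (ketimine) | C1C=C(C)C(=O)[C@]2(C)CCC(=N)C(C)(C)[C@@H]12 | intermediate (not isolated)
6 | (5R,10R)-11-nordrim-7-ene-3,9-dione | C1C=C(C)C(=O)[C@]2(C)CCC(=O)C(C)(C)[C@@H]12 | intermediate
7 | (5R,10R)-3,3-dimethoxy-11-nordrim-7-en-9-one | C1C=C(C)C(=O)[C@]2(C)CCC(OC)(OC)C(C)(C)[C@@H]12 | intermediate
8 | (5R,10R)-3,3-dimethoxy-11-nordrim-6-en-9-one (C8 epimers) | C1=CC(C)C(=O)[C@]2(C)CCC(OC)(OC)C(C)(C)[C@@H]12 | intermediate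
9 | (5R,6S,7R,10R)-6,7-epoxy-3,3-dimethoxy-11-nordriman-9-one (C8 epimers) | [C@@H]12O[C@@H]1C(C)C(=O)[C@]3(C)CCC(OC)(OC)C(C)(C)[C@@H]23 | intermediate (not isolated)
10 | (5R,6R,10R)-6-hydroxy-3,3-dimethoxy-11-nordrim-7-en-9-one | O[C@@H]1C=C(C)C(=O)[C@]2(C)CCC(OC)(OC)C(C)(C)[C@@H]12 | intermediate
11 | (5S,6R,9R,10R)-9,11-epoxy-3,3-dimethoxydrim-7-en-6-ol | O[C@@H]1C=C(C)[C@]3(CO3)[C@]2(C)CCC(OC)(OC)C(C)(C)[C@@H]12 | intermediate
12 | (5S,6R,9R,10S)-3,3-dimethoxydrim-7-ene-6,11-diol | O[C@@H]1C=C(C)[C@@H](CO)[C@]2(C)CCC(OC)(OC)C(C)(C)[C@@H]12 | intermediate (not isolated)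
13 | (5S,6R,9R,10S)-6,11-dihydroxydrim-7-en-3-one | O[C@@H]1C=C(C)[C@@H](CO)[C@]2(C)CCC(=O)C(C)(C)[C@@H]12 | intermediate
14 | umbelliferone, 7-hydroxy-2H-chromen-2-one | Oc1ccc2ccc(=O)oc2c1 | starting material
15 | (5S,6R,9R,10S)-6-hydroxy-11-[(2-oxo-2H-chromen-7-yl)oxy]drim-7-en-3-one | O[C@@H]1C=C(C)[C@@H](COc2ccc3ccc(=O)oc3c2)[C@]2(C)CCC(=O)C(C)(C)[C@@H]12 | intermediate
16 | (5S,6R,9R,10S)-6-acetoxy-11-[(2-oxo-2H-chromen-7-yl)oxy]drim-7-en-3-one | CC(=O)O[C@@H]1C=C(C)[C@@H](COc2ccc3ccc(=O)oc3c2)[C@]2(C)CCC(=O)C(C)(C)[C@@H]12 | target

## Step count and least certain steps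

Total step count: 10. Longest linear sequence: 10 steps (1 → 16).

**Step 3 (key step).** The 6-exo addition of a tertiary radical to a nitrile is slow, so the radical may be quenched first, which would simply hydrogenate the isopropenyl group. Conjugate reduction of the enone by the metal hydride could also compete. Fallback: starting from 4, Markovnikov hydrobromination of the isopropenyl group (HBr, AcOH, 0 °C) should give 3-[(1R,6S)-6-(2-bromopropan-2-yl)-1,3-dimethyl-2-oxocyclohex-3-en-1-yl]propanenitrile F1. A tin hydride chain reaction (Bu3SnH by syringe pump, AIBN, benzene, 80 °C, then aqueous acid) would generate the same radical at a very low hydrogen-donor concentration, so that ring closure can win. The route is rejoined at 6.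

**Step 2.** The lithiated nitrile formed after the Michael addition may add back to C7 of the enone in a second Michael reaction and close a bicyclo[2.2.2]octanone, or it may polymerise acrylonitrile. Fallback: starting from 2, the enolate is alkylated with allyl bromide (same facial course) to (5R,6R)-2,6-dimethyl-6-(prop-2-en-1-yl)-5-(prop-1-en-2-yl)cyclohex-2-en-1-one F2. An aldehyde-selective Wacker oxidation of the monosubstituted alkene (PdCl2(PhCN)2, CuCl2, AgNO2, t-BuOH/MeNO2, O2) gives 3-[(1R,6R)-1,3-dimethyl-2-oxo-6-(prop-1-en-2-yl)cyclohex-3-en-1-yl]propanal F3. Iodine in aqueous ammonia converts the aldehyde into the nitrile, and the route is rejoined at 4.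

**Step 6.** The β,γ-enone may slip back into conjugation before it is oxidised, and the small peracid may not fully distinguish the two faces or may start a Baeyer–Villiger oxidation. Fallback: starting from 8, dihydroxylation with the bulkier OsO4 (cat.) and NMO on the open face should give (5R,6S,7R,10R)-6,7-dihydroxy-3,3-dimethoxy-11-nordriman-9-one F4. Base-induced β-elimination of the C7 hydroxyl (DBU, CH2Cl2) returns to 10.

**Step 8.** The hydride may be delivered to the distal allyl terminus C7, which would move the alkene to C8=C9, or the allyl complex may undergo β-hydride elimination to a diene. Fallback: starting from 10, Wittig methylenation of the C9 ketone (Ph3PCH3Br, KOt-Bu, toluene, 90 °C) gives (5S,6R,10R)-3,3-dimethoxydrima-7,9(11)-dien-6-ol F5. Hydroboration of the exocyclic methylene with 9-BBN places hydrogen on C9 from the open face; oxidation (NaBO3) gives 12, and acid returns to 13.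

**Step 9.** Substitution at the β-branched primary carbon next to quaternary C10 may be slow, which would let activation of the C6 hydroxyl or elimination compete. Fallback: starting from 13, selective sulfonylation of the primary alcohol (TsCl, pyridine, 0 °C) gives (5S,6R,9R,10S)-6-hydroxy-11-(4-methylbenzenesulfonyloxy)drim-7-en-3-one F6. Displacement with the potassium salt of 14 (K2CO3, DMF, 60 °C) rejoins the route at 15.

## Further compounds

F1 | step 3 | 3-[(1R,6S)-6-(2-bromopropan-2-yl)-1,3-dimethyl-2-oxocyclohex-3-en-1-yl]propanenitrile | C1C=C(C)C(=O)[C@](C)(CCC#N)[C@H]1C(C)(C)Br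
F2 | step 2 | (5R,6R)-2,6-dimethyl-6-(prop-2-en-1-yl)-5-(prop-1-en-2-yl)cyclohex-2-en-1-one | C1C=C(C)C(=O)[C@](C)(CC=C)[C@H]1C(C)=C
F3 | step 2 | 3-[(1R,6R)-1,3-dimethyl-2-oxo-6-(prop-1-en-2-yl)cyclohex-3-en-1-yl]propanal | C1C=C(C)C(=O)[C@](C)(CCC=O)[C@H]1C(C)=C
F4 | step 6 | (5R,6S,7R,10R)-6,7-dihydroxy-3,3-dimethoxy-11-nordriman-9-one (C8 epimers) | O[C@@H]1[C@H](O)C(C)C(=O)[C@]2(C)CCC(OC)(OC)C(C)(C)[C@@H]12
F5 | step 8 | (5S,6R,10R)-3,3-dimethoxydrima-7,9(11)-dien-6-ol | O[C@@H]1C=C(C)C(=C)[C@]2(C)CCC(OC)(OC)C(C)(C)[C@@H]12
F6 | step 9 | (5S,6R,9R,10S)-6-hydroxy-11-(4-methylbenzenesulfonyloxy)drim-7-en-3-one | O[C@@H]1C=C(C)[C@@H](COS(=O)(=O)c2ccc(C)cc2)[C@]2(C)CCC(=O)C(C)(C)[C@@H]12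
A1 | alternative 1 | 7-{[(2E,6E,10R)-10,11-epoxy-3,7,11-trimethyldodeca-2,6-dien-1-yl]oxy}-2H-chromen-2-one | CC1(C)O[C@@H]1CC/C(C)=C/CC/C(C)=C/COc1ccc2ccc(=O)oc2c1
A2 | alternative 1 | (3R,5S,9R,10R)-3-hydroxy-11-[(2-oxo-2H-chromen-7-yl)oxy]drim-7-ene | C1C=C(C)[C@@H](COc2ccc3ccc(=O)oc3c2)[C@]2(C)CC[C@@H](O)C(C)(C)[C@@H]12
A3 | alternative 1 | 11-[(2-oxo-2H-chromen-7-yl)oxy]drim-7-ene-3,6-dione | O=C1C=C(C)[C@@H](COc2ccc3ccc(=O)oc3c2)[C@]2(C)CCC(=O)C(C)(C)[C@@H]12
A4 | alternative 2 | (R)-Wieland–Miescher ketone | C[C@@]12CCC(=O)C=C1CCCC2=O
A5 | alternative 2 | (R)-5,5,8a-trimethyl-3,4,8,8a-tetrahydronaphthalene-1,6(2H,7H)-dione | C[C@@]12CCC(=O)C(C)(C)C1=CCCC2=O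
A6 | alternative 3 | 4,4-dimethoxy-2,6-dimethylcyclohexa-2,5-dien-1-one | COC1(OC)C=C(C)C(=O)C(C)=C1
A7 | alternative 3 | 4-methyl-3-(triisopropylsilyloxy)penta-1,3-diene | C=CC(O[Si](C(C)C)(C(C)C)C(C)C)=C(C)C
A8 | alternative 3 | cis-fused (5S,10R)-6,6-dimethoxy-3-(triisopropylsilyloxy)-11-nordrima-2,7-dien-9-one | COC1(OC)C=C(C)C(=O)[C@]2(C)CC=C(O[Si](C(C)C)(C(C)C)C(C)C)C(C)(C)[C@H]12
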